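I began with the easy step in this flask, the dissolving of the gas.

    substrate + partner → product, rate k1*[substrate]*[partner]^1.5 (k1 = 16000 M⁻¹·⁵ h⁻¹)
    partner → decomposed reagent (k2 = 0.50 h⁻¹)
    crystals ⇌ product, rate k3*(cs3 - [product]) while solid is left; crystals form when [product] > cs3 (cs3 = 5.2 mM, k3 = 4.6 h⁻¹)
    gas ⇌ partner, rate k4*(csat - [partner]) (k4 = 5.8 h⁻¹, csat = 1.1 mM)

substrate 12 mM; gas 1.1 mM (held); time 5.0 h

- product is meant together with its crystals
- solid, in amounts per volume of the solution: crystals
- at the start none of partner is dissolved
- the reaction counts as stopped when no species that holds the substrate changes by six tenths of a point or more over the second half of the time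
- run time (flask): 5.0 h

- the state of affairs at 5.0 h: stopped, and by what, or still going (forward and back rates have come level / it is still moving / all of the substrate has reacted)
- the product standing at 5.0 h, as a percentage of the substrate charged

Does dissolved partner, B, follow a level of its own? Transfer relaxes within 0.172 h, far shorter than the run, so in this flask I set supply equal to use (a quasi-steady state).

Is supply ample? Partner at its saturation concentration, csat, with the substrate as charged, would be consumed at 7.00 mM h⁻¹ against a full transfer of 6.38 mM h⁻¹. Their ratio is the demand ratio D = 1.10, and two passes through the balance gave B = 0.582 mM, below csat.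

How far does substrate get? At standing B it decays pseudo-first-order with a constant equal to the rate constant times B√B, here 0.225 h⁻¹. My reckoning with that constant held throughout gave 3.90 mM of substrate at the end. At that lower demand the balance gave B = 0.791 mM, higher than my first figure, and a constant of 0.356 h⁻¹. The mean of the two, the balance constant K = 0.290 h⁻¹, gave a conversion of 76.6 %. Crystals count as product, so this is my yield. By K, substrate still fell by a factor of 2.06 between the midpoint and the end, so I committed to a flask still moving.

The forecast said it is still moving, with 75 % of product (range 71 % to 79 %), on the grounds that “Gas transfer limits the reaction”. My figure lay above its figure.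

At 5.0 h the flask stood thus: it is still moving, with 77.0 % of product. At 2.04 h partner was being made 1.02 times faster than it was used up, each step taken net. K gives substrate a half-life of 2.39 h, and the flask held 53.9 % of its substrate at 2.50 h.

With 4.8 mM of substrate, the neighbour flask has D = 0.439. Its balance gives B = 0.758 mM, then 0.946 mM, so K = 0.400 h⁻¹ and a conversion of 86.5 %. The neighbour flask gave 86.5 %.

The rate constants were chosen freely, and the outcome is calculated.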